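**Retrosynthetic overview**

1. Side chain (C1–C8): target ⇐ (E)-enal (Colvin homologation) ⇐ allyl-oxirane (cross-metathesis) ⇐ epoxy triflate + vinyl–copper ⇐ (Z)-allylic alcohol (Katsuki–Sharpless epoxidation sets C6/C7) ⇐ homopropargylic bromide + formaldehyde.
2. C9 and C12: chelation-controlled allenylstannane addition to an oxolane-2-carbaldehyde, then SN2 bromination with inversion; the ring bromide likewise by SN2 on an all-cis oxolan-3-ol.
3. Oxolane (key step): the all-cis oxolan-3-ol ⇐ a 4-methylidene-1,3-dioxolane by an aluminium-promoted 1,3 O→C shift with in-flask ketone reduction. The acetal carbon becomes oxolane C5 and the exocyclic methylene becomes C4, so the C4–C5 ring bond is the one made. The dioxolane comes from (R)-2-hydroxybutanoic acid and a silyloxyacetaldehyde.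
4. Enabling feature: in the oxolane the array O1–C2(Et)–C3(Br)–C4H2–C5 has the heteroatom-bearing C3 between the ethyl-bearing C2 and the unsubstituted C4 methylene. At the C3-ketone level the ring is therefore the 1,3-shift isomer of the enol acetal of a 2,5-disubstituted 1,3-dioxolan-4-one (acid carbon = C3, α-carbon = C2, aldehyde carbon = C5, added methylene = C4).
5. Ring order: 1,3-dioxolane (temporary, step 1) → oxolane (step 3, from the dioxolane) → oxirane (step 11).

Key step: step 3

Remark on the chemistry: the chain is numbered C1 (alkyne CH) to C15 (ethyl CH3). Read from the SMILES, the target is 3E,6S,7R,9S,10R,12S,13R, with a cis-oxirane and a 2,5-cis/2,3-trans oxolane. All reagents named under Conditions are assumed to be purchased.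

**Step 1**
Reactants: 1 (2R)-2-hydroxybutanoic acid; 2 {[tert-butyl(dimethyl)silyl]oxy}acetaldehyde
Product: 4 (2R,5R)-2-({[tert-butyl(dimethyl)silyl]oxy}methyl)-5-ethyl-1,3-dioxolan-4-one, via bis(trimethylsilyl) derivative 3 (not isolated)
Conditions: (Me3Si)2NH (1.2 equiv), CH2Cl2, rt, then evaporate; 2 (1.2 equiv), Me3SiOTf (10 mol %), CH2Cl2, −78 °C; pyridine quench
Reagents that add atoms: none
Why: silyl-triflate-catalysed acetalisation of the bis-silylated α-hydroxy acid with the aldehyde should give the 1,3-dioxolan-4-one under kinetic control, the new acetal centre forming cis to the ethyl group (both substituents pseudo-equatorial on the envelope) while the α-stereocentre of 1 is untouched.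

**Step 2**
Reactants: 4 (2R,5R)-2-({[tert-butyl(dimethyl)silyl]oxy}methyl)-5-ethyl-1,3-dioxolan-4-one
Product: 5 tert-butyl{[(2R,5R)-5-ethyl-4-methylidene-1,3-dioxolan-2-yl]methoxy}dimethylsilane
Conditions: Cp2TiMe2 (2.2 equiv), toluene, 65 °C, dark; filtration through basic alumina
Reagents that add atoms: dimethyltitanocene (Cp2TiMe2), C[Ti](C)(C1C=CC=C1)C1C=CC=C1
Why: Petasis methylenation (Cp2Ti=CH2 formed thermally) olefinates lactone-type carbonyls without acid, so the acetal, the silyl ether and both stereocentres should survive and the acid-labile enol acetal is obtained directly.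

**Step 3**
Reactants: 5 tert-butyl{[(2R,5R)-5-ethyl-4-methylidene-1,3-dioxolan-2-yl]methoxy}dimethylsilane
Product: 7 (2R,3R,5R)-5-({[tert-butyl(dimethyl)silyl]oxy}methyl)-2-ethyloxolan-3-ol, via oxolan-3-one 6 (not isolated)
Conditions: iBu3Al (3 equiv), toluene, −78 → −20 °C; aq. Rochelle salt
Reagents that add atoms: none
Why: iBu3Al coordinates the enol-ether oxygen of the 4-methylidene-1,3-dioxolane and cleaves the acetal C2–O3 bond to an oxocarbenium ion (O1=C2) ion-paired with a tethered aluminium enolate, whose methylene terminus then bonds to the former acetal carbon (a 1,3 O→C shift) to give oxolan-3-one 6, and an isobutyl group of the reagent then transfers hydride to the aluminium-bound ketone to give 7. The closest known reaction type is the Petasis–Ferrier rearrangement, whose 1,3-dioxolane version run with iBu3Al is a known rearrangement–reduction route to 2,5-cis oxolan-3-ols. The oxolane closes by a 5-(enolendo)-endo-trig attack of the enolate carbon on the oxocarbenium carbon, feasible because the ion pair collapses before the partners separate or reorient. The new stereocentre at oxolane C5 is controlled by the acetal carbon of 5 (the C–C bond forms on the face the C–O bond left, so cis-5 gives the 2,5-cis ketone, which is also the arrangement with both substituents pseudo-equatorial), and the carbinol centre C3 is set by hydride delivery to the ketone face anti to the two cis substituents, giving the all-cis alcohol. The step needs cleavage of C2–O3 and not C2–O1, secured by the enol ether because only O3 can leave as an enolate; it needs C-attack at the acetal carbon alone, secured by the saturated CH2OSi substituent, which offers no allylic terminus for a competing [3,3] shift; and it needs recombination to outrun hydride reduction of the oxocarbenium ion, which the low temperature and the intramolecular recombination should ensure.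

**Step 4**
Reactants: 7 (2R,3R,5R)-5-({[tert-butyl(dimethyl)silyl]oxy}methyl)-2-ethyloxolan-3-ol
Product: 8 {[(2R,4S,5R)-4-bromo-5-ethyloxolan-2-yl]methoxy}(tert-butyl)dimethylsilane
Conditions: CBr4 (3 equiv), P(n-Oct)3 (3 equiv), 1-methylcyclohexene, toluene, 70 °C
Reagents that add atoms: carbon tetrabromide, BrC(Br)(Br)Br
Why: Appel bromination (oxyphosphonium formation, then SN2 attack of bromide) inverts C3, the bromide entering from the ring face that carries no substituent, which should give the 2,3-trans bromide while the alkene scavenger traps HBr and protects the silyl ether.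

**Step 5**
Reactants: 8 {[(2R,4S,5R)-4-bromo-5-ethyloxolan-2-yl]methoxy}(tert-butyl)dimethylsilane
Product: 9 [(2R,4S,5R)-4-bromo-5-ethyloxolan-2-yl]methanol
Conditions: HF·pyridine, pyridine, THF, 0 °C → rt
Reagents that add atoms: none
Why: fluoride-mediated cleavage of the primary silyl ether under buffered, weakly acidic conditions should avoid base-induced elimination of the secondary bromide.

**Step 6**
Reactants: 9 [(2R,4S,5R)-4-bromo-5-ethyloxolan-2-yl]methanol
Product: 10 (2R,4S,5R)-4-bromo-5-ethyloxolane-2-carbaldehyde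
Conditions: Dess–Martin periodinane (1.3 equiv), NaHCO3, CH2Cl2, 0 °C → rt; used crude
Reagents that add atoms: none
Why: Dess–Martin oxidation of the primary alcohol under buffered neutral conditions should give the α-alkoxy aldehyde without epimerisation at the ring carbon next to the carbonyl.

**Step 7**
Reactants: 10 (2R,4S,5R)-4-bromo-5-ethyloxolane-2-carbaldehyde
Product: 11 (1R)-1-[(2R,4S,5R)-4-bromo-5-ethyloxolan-2-yl]but-3-yn-1-ol
Conditions: MgBr2·OEt2 (3 equiv), CH2Cl2, −20 °C, 15 min; H2C=C=CHSnBu3 (1.5 equiv), −20 → 0 °C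
Reagents that add atoms: allenyltributylstannane, C=C=C[Sn](CCCC)(CCCC)CCCC
Why: Lewis-acid-mediated SE2′ addition of the allenylstannane under chelation control (MgBr2 bridges the aldehyde oxygen and the ring oxygen and the nucleophile attacks the face anti to the ring CH2) should give the threo (1R) homopropargylic alcohol.

**Step 8**
Reactants: 11 (1R)-1-[(2R,4S,5R)-4-bromo-5-ethyloxolan-2-yl]but-3-yn-1-ol
Product: 12 (2R,3S,5R)-3-bromo-5-[(1S)-1-bromobut-3-yn-1-yl]-2-ethyloxolane
Conditions: CBr4 (2 equiv), P(n-Oct)3 (2 equiv), 1-methylcyclohexene, toluene, 60 °C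
Reagents that add atoms: carbon tetrabromide, BrC(Br)(Br)Br
Why: a second Appel bromination, in which SN2 inversion converts the (R)-carbinol into the (S)-bromide required at C9.

**Step 9**
Reactants: 12 (2R,3S,5R)-3-bromo-5-[(1S)-1-bromobut-3-yn-1-yl]-2-ethyloxolane
Product: 13 (5S)-5-bromo-5-[(2R,4S,5R)-4-bromo-5-ethyloxolan-2-yl]pent-2-yn-1-ol
Conditions: n-BuLi (1.05 equiv), THF, −78 °C, 10 min; HCHO (gas from cracked paraformaldehyde), −78 °C; AcOH quench at −78 °C
Reagents that add atoms: formaldehyde, C=O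
Why: hydroxymethylation of a terminal alkyne, in which deprotonation of the alkyne C–H and addition of the lithium acetylide to monomeric formaldehyde at −78 °C should outrun E2 loss of HBr.

**Step 10**
Reactants: 13 (5S)-5-bromo-5-[(2R,4S,5R)-4-bromo-5-ethyloxolan-2-yl]pent-2-yn-1-ol
Product: 14 (2Z,5S)-5-bromo-5-[(2R,4S,5R)-4-bromo-5-ethyloxolan-2-yl]pent-2-en-1-ol
Conditions: H2 (1 atm), Pd/CaCO3/Pb(OAc)2 (Lindlar catalyst), quinoline, EtOAc, rt
Reagents that add atoms: none
Why: Lindlar semihydrogenation adds H2 syn on the poisoned palladium surface to give the (Z)-allylic alcohol, and unactivated secondary C–Br bonds should not be hydrogenolysed under these conditions.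

**Step 11**
Reactants: 14 (2Z,5S)-5-bromo-5-[(2R,4S,5R)-4-bromo-5-ethyloxolan-2-yl]pent-2-en-1-ol
Product: 15 {(2S,3R)-3-[(2S)-2-bromo-2-[(2R,4S,5R)-4-bromo-5-ethyloxolan-2-yl]ethyl]oxiran-2-yl}methanol
Conditions: Ti(OiPr)4 (0.3 equiv), L-(+)-diethyl tartrate (0.36 equiv), t-BuOOH (2 equiv, in decane), 4 Å molecular sieves, CH2Cl2, −20 °C, 2–3 d
Reagents that add atoms: tert-butyl hydroperoxide, CC(C)(C)OO
Why: Katsuki–Sharpless asymmetric epoxidation under reagent control, in which the titanium complex of L-(+)-diethyl tartrate delivers oxygen to the face of the (Z)-allylic alcohol that gives the (2S,3R)-epoxy alcohol, that is the cis-oxirane with the 6S,7R configuration, the alkene geometry being retained.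

**Step 12**
Reactants: 15 {(2S,3R)-3-[(2S)-2-bromo-2-[(2R,4S,5R)-4-bromo-5-ethyloxolan-2-yl]ethyl]oxiran-2-yl}methanol
Product: 16 {(2S,3R)-3-[(2S)-2-bromo-2-[(2R,4S,5R)-4-bromo-5-ethyloxolan-2-yl]ethyl]oxiran-2-yl}methyl trifluoromethanesulfonate
Conditions: Tf2O (1.1 equiv), 2,6-lutidine (1.5 equiv), CH2Cl2, −78 °C; cold aqueous work-up, used at once
Reagents that add atoms: trifluoromethanesulfonic anhydride, O=S(=O)(OS(=O)(=O)C(F)(F)F)C(F)(F)F
Why: O-sulfonylation of the primary alcohol at −78 °C with a hindered base should give the primary triflate without opening the oxirane.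

**Step 13**
Reactants: 16 {(2S,3R)-3-[(2S)-2-bromo-2-[(2R,4S,5R)-4-bromo-5-ethyloxolan-2-yl]ethyl]oxiran-2-yl}methyl trifluoromethanesulfonate
Product: 17 (2R,3S,5R)-3-bromo-5-{(1S)-1-bromo-2-[(2R,3S)-3-(prop-2-en-1-yl)oxiran-2-yl]ethyl}-2-ethyloxolane
Conditions: CH2=CHMgBr (2 equiv), CuBr·SMe2 (10 mol %), Et2O/THF, −78 → −40 °C
Reagents that add atoms: vinylmagnesium bromide, C=C[Mg]Br
Why: copper-catalysed coupling of a Grignard reagent with a primary epoxy triflate substitutes at the CH2–OTf carbon much faster than the organocopper opens the oxirane or attacks the secondary bromides, so no stereocentre is touched.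

**Step 14**
Reactants: 17 (2R,3S,5R)-3-bromo-5-{(1S)-1-bromo-2-[(2R,3S)-3-(prop-2-en-1-yl)oxiran-2-yl]ethyl}-2-ethyloxolane
Product: 18 (2E)-4-{(2S,3R)-3-[(2S)-2-bromo-2-[(2R,4S,5R)-4-bromo-5-ethyloxolan-2-yl]ethyl]oxiran-2-yl}but-2-enal
Conditions: (E)-crotonaldehyde (10 equiv), second-generation Grubbs catalyst RuCl2(=CHPh)(PCy3)(SIMes) (5 mol %), CH2Cl2, 40 °C
Reagents that add atoms: (E)-but-2-enal (crotonaldehyde), C/C=C/C=O
Why: olefin cross-metathesis of the terminal alkene with excess crotonaldehyde should give the (E)-enal under thermodynamic control, the oxirane and the bromides being inert to the ruthenium carbene.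

**Step 15**
Reactants: 18 (2E)-4-{(2S,3R)-3-[(2S)-2-bromo-2-[(2R,4S,5R)-4-bromo-5-ethyloxolan-2-yl]ethyl]oxiran-2-yl}but-2-enal
Product: 19 (2R,3S,5R)-3-bromo-5-[(1S)-1-bromo-2-{(2R,3S)-3-[(2E)-pent-2-en-4-yn-1-yl]oxiran-2-yl}ethyl]-2-ethyloxolane (target)
Conditions: Me3SiCHN2 (1.5 equiv), LiN(iPr)2 (1.4 equiv), THF, −78 °C, 30 min; then 18, −78 → −20 °C; AcOH quench
Reagents that add atoms: (trimethylsilyl)diazomethane, C[Si](C)(C)C=[N+]=[N-]
Why: Colvin homologation (addition of lithiated trimethylsilyldiazomethane to the aldehyde, Peterson-type elimination, loss of N2 and 1,2-hydrogen shift of the alkylidene carbene) should give the terminal alkyne with the E alkene intact, the fast addition at −78 °C preceding any base attack on the allylic oxirane.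

**Compound list**

1 | (2R)-2-hydroxybutanoic acid | CC[C@@H](O)C(=O)O | starting material
2 | {[tert-butyl(dimethyl)silyl]oxy}acetaldehyde | CC(C)(C)[Si](C)(C)OCC=O | starting material
3 | trimethylsilyl (2R)-2-[(trimethylsilyl)oxy]butanoate | CC[C@@H](O[Si](C)(C)C)C(=O)O[Si](C)(C)C | intermediate (not isolated)
4 | (2R,5R)-2-({[tert-butyl(dimethyl)silyl]oxy}methyl)-5-ethyl-1,3-dioxolan-4-one (cis) | CC(C)(C)[Si](C)(C)OC[C@@H]1O[C@H](CC)C(=O)O1 | intermediate
5 | tert-butyl{[(2R,5R)-5-ethyl-4-methylidene-1,3-dioxolan-2-yl]methoxy}dimethylsilane | CC(C)(C)[Si](C)(C)OC[C@@H]1O[C@H](CC)C(=C)O1 | intermediate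
6 | (2R,5R)-5-({[tert-butyl(dimethyl)silyl]oxy}methyl)-2-ethyloxolan-3-one (2,5-cis) | CC(C)(C)[Si](C)(C)OC[C@H]1CC(=O)[C@@H](CC)O1 | intermediate (not isolated)
7 | (2R,3R,5R)-5-({[tert-butyl(dimethyl)silyl]oxy}methyl)-2-ethyloxolan-3-ol (all-cis) | CC(C)(C)[Si](C)(C)OC[C@H]1C[C@@H](O)[C@@H](CC)O1 | intermediate
8 | {[(2R,4S,5R)-4-bromo-5-ethyloxolan-2-yl]methoxy}(tert-butyl)dimethylsilane | CC(C)(C)[Si](C)(C)OC[C@H]1C[C@H](Br)[C@@H](CC)O1 | intermediate
9 | [(2R,4S,5R)-4-bromo-5-ethyloxolan-2-yl]methanol | OC[C@H]1C[C@H](Br)[C@@H](CC)O1 | intermediate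
10 | (2R,4S,5R)-4-bromo-5-ethyloxolane-2-carbaldehyde | O=C[C@H]1C[C@H](Br)[C@@H](CC)O1 | intermediate
11 | (1R)-1-[(2R,4S,5R)-4-bromo-5-ethyloxolan-2-yl]but-3-yn-1-ol | C#CC[C@@H](O)[C@H]1C[C@H](Br)[C@@H](CC)O1 | intermediate
12 | (2R,3S,5R)-3-bromo-5-[(1S)-1-bromobut-3-yn-1-yl]-2-ethyloxolane | C#CC[C@H](Br)[C@H]1C[C@H](Br)[C@@H](CC)O1 | intermediate
13 | (5S)-5-bromo-5-[(2R,4S,5R)-4-bromo-5-ethyloxolan-2-yl]pent-2-yn-1-ol | OCC#CC[C@H](Br)[C@H]1C[C@H](Br)[C@@H](CC)O1 | intermediate
14 | (2Z,5S)-5-bromo-5-[(2R,4S,5R)-4-bromo-5-ethyloxolan-2-yl]pent-2-en-1-ol | OC/C=C\C[C@H](Br)[C@H]1C[C@H](Br)[C@@H](CC)O1 | intermediate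
15 | {(2S,3R)-3-[(2S)-2-bromo-2-[(2R,4S,5R)-4-bromo-5-ethyloxolan-2-yl]ethyl]oxiran-2-yl}methanol (cis-oxirane) | OC[C@@H]1O[C@@H]1C[C@H](Br)[C@H]1C[C@H](Br)[C@@H](CC)O1 | intermediate
16 | {(2S,3R)-3-[(2S)-2-bromo-2-[(2R,4S,5R)-4-bromo-5-ethyloxolan-2-yl]ethyl]oxiran-2-yl}methyl trifluoromethanesulfonate | FC(F)(F)S(=O)(=O)OC[C@@H]1O[C@@H]1C[C@H](Br)[C@H]1C[C@H](Br)[C@@H](CC)O1 | intermediate
17 | (2R,3S,5R)-3-bromo-5-{(1S)-1-bromo-2-[(2R,3S)-3-(prop-2-en-1-yl)oxiran-2-yl]ethyl}-2-ethyloxolane | C=CC[C@@H]1O[C@@H]1C[C@H](Br)[C@H]1C[C@H](Br)[C@@H](CC)O1 | intermediate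
18 | (2E)-4-{(2S,3R)-3-[(2S)-2-bromo-2-[(2R,4S,5R)-4-bromo-5-ethyloxolan-2-yl]ethyl]oxiran-2-yl}but-2-enal | O=C/C=C/C[C@@H]1O[C@@H]1C[C@H](Br)[C@H]1C[C@H](Br)[C@@H](CC)O1 | intermediate
19 | (2R,3S,5R)-3-bromo-5-[(1S)-1-bromo-2-{(2R,3S)-3-[(2E)-pent-2-en-4-yn-1-yl]oxiran-2-yl}ethyl]-2-ethyloxolane | C#C/C=C/C[C@@H]1O[C@@H]1C[C@H](Br)[C@H]1C[C@H](Br)[C@@H](CC)O1 | target

**Step count and risks**

Total step count: 15. Longest linear sequence: 15 steps (from 1).

Steps most likely to fail:

1. Step 3 (key step). What may go wrong: hydride transfer from iBu3Al to the oxocarbenium ion before the ring closes (reductive opening of the acetal), or dissociation of the ion pair with loss of the 2,5-cis relationship, or hydride delivery to the wrong ketone face. The fallback makes the same ring bond by a rhodium-carbenoid C–H insertion; it sets out from 1 and returns to the route at 10. O-Allylation of 1 (NaH, allyl bromide, THF) gives (2R)-2-(prop-2-en-1-yloxy)butanoic acid F1. Oxalyl chloride converts it into (2R)-2-(prop-2-en-1-yloxy)butanoyl chloride F2, and diazomethane gives (3R)-1-diazo-3-(prop-2-en-1-yloxy)pentan-2-one F3. Rh2(OAc)4 (1 mol %, CH2Cl2, rt) should insert the carbenoid into the allylic C–H bond next to the ether oxygen, a known 2,5-cis-selective route to oxolan-3-ones, giving (2R,5R)-5-ethenyl-2-ethyloxolan-3-one F4. LiBH(s-Bu)3 (THF, −78 °C) reduces it from the open face to (2R,3R,5R)-5-ethenyl-2-ethyloxolan-3-ol F5. Appel bromination (CBr4, P(n-Oct)3) gives (2R,3S,5R)-3-bromo-5-ethenyl-2-ethyloxolane F6, and ozonolysis (O3, then Me2S) gives aldehyde 10.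

2. Step 9. What may go wrong: E2 loss of HBr across C8–C9 (the C8 hydrogens are propargylic) under the basic conditions, competing with acetylide formation and addition. The fallback forms the C5–C6 bond before the base-labile bromide is installed; it sets out from 11 and returns at 13. The dianion of 11 (n-BuLi, 2.1 equiv, THF, −78 °C) with formaldehyde gives (5R)-5-[(2R,4S,5R)-4-bromo-5-ethyloxolan-2-yl]pent-2-yne-1,5-diol F7. Selective silylation of the primary hydroxyl (TBSCl, imidazole, CH2Cl2, −20 °C) gives (1R)-1-[(2R,4S,5R)-4-bromo-5-ethyloxolan-2-yl]-5-{[tert-butyl(dimethyl)silyl]oxy}pent-3-yn-1-ol F8. Appel bromination with inversion gives {[(5S)-5-bromo-5-[(2R,4S,5R)-4-bromo-5-ethyloxolan-2-yl]pent-2-yn-1-yl]oxy}(tert-butyl)dimethylsilane F9, and HF·pyridine releases 13.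

3. Step 15. What may go wrong: γ-deprotonation of the enal by the lithium base and opening of the neighbouring oxirane before or after the diazo reagent adds. The fallback builds the enyne by sp2–sp coupling without an aldehyde or a strong base; it sets out from 17 and returns at 19. Cross-metathesis of 17 with vinylboronic acid pinacol ester (second-generation Grubbs catalyst RuCl2(=CHPh)(PCy3)(SIMes), CH2Cl2, 40 °C) should give 2-[(1E)-3-{(2S,3R)-3-[(2S)-2-bromo-2-[(2R,4S,5R)-4-bromo-5-ethyloxolan-2-yl]ethyl]oxiran-2-yl}prop-1-en-1-yl]-4,4,5,5-tetramethyl-1,3,2-dioxaborolane F10. Suzuki–Miyaura coupling with (bromoethynyl)triisopropylsilane (Pd(PPh3)4, aq. K3PO4, THF, rt) gives (2R,3S,5R)-3-bromo-5-[(1S)-1-bromo-2-{(2R,3S)-3-[(2E)-5-(triisopropylsilyl)pent-2-en-4-yn-1-yl]oxiran-2-yl}ethyl]-2-ethyloxolane F11. Bu4NF buffered with AcOH (THF, 0 °C) then gives 19.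

**Further compounds**

F1 | step 3 | (2R)-2-(prop-2-en-1-yloxy)butanoic acid | CC[C@@H](OCC=C)C(=O)O
F2 | step 3 | (2R)-2-(prop-2-en-1-yloxy)butanoyl chloride | CC[C@@H](OCC=C)C(=O)Cl
F3 | step 3 | (3R)-1-diazo-3-(prop-2-en-1-yloxy)pentan-2-one | CC[C@@H](OCC=C)C(=O)C=[N+]=[N-]
F4 | step 3 | (2R,5R)-5-ethenyl-2-ethyloxolan-3-one | C=C[C@H]1CC(=O)[C@@H](CC)O1
F5 | step 3 | (2R,3R,5R)-5-ethenyl-2-ethyloxolan-3-ol | C=C[C@H]1C[C@@H](O)[C@@H](CC)O1
F6 | step 3 | (2R,3S,5R)-3-bromo-5-ethenyl-2-ethyloxolane | C=C[C@H]1C[C@H](Br)[C@@H](CC)O1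
F7 | step 9 | (5R)-5-[(2R,4S,5R)-4-bromo-5-ethyloxolan-2-yl]pent-2-yne-1,5-diol | OCC#CC[C@@H](O)[C@H]1C[C@H](Br)[C@@H](CC)O1
F8 | step 9 | (1R)-1-[(2R,4S,5R)-4-bromo-5-ethyloxolan-2-yl]-5-{[tert-butyl(dimethyl)silyl]oxy}pent-3-yn-1-ol | CC(C)(C)[Si](C)(C)OCC#CC[C@@H](O)[C@H]1C[C@H](Br)[C@@H](CC)O1
F9 | step 9 | {[(5S)-5-bromo-5-[(2R,4S,5R)-4-bromo-5-ethyloxolan-2-yl]pent-2-yn-1-yl]oxy}(tert-butyl)dimethylsilane | CC(C)(C)[Si](C)(C)OCC#CC[C@H](Br)[C@H]1C[C@H](Br)[C@@H](CC)O1
F10 | step 15 | 2-[(1E)-3-{(2S,3R)-3-[(2S)-2-bromo-2-[(2R,4S,5R)-4-bromo-5-ethyloxolan-2-yl]ethyl]oxiran-2-yl}prop-1-en-1-yl]-4,4,5,5-tetramethyl-1,3,2-dioxaborolane | CC1(C)OB(/C=C/C[C@@H]2O[C@@H]2C[C@H](Br)[C@H]2C[C@H](Br)[C@@H](CC)O2)OC1(C)C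
F11 | step 15 | (2R,3S,5R)-3-bromo-5-[(1S)-1-bromo-2-{(2R,3S)-3-[(2E)-5-(triisopropylsilyl)pent-2-en-4-yn-1-yl]oxiran-2-yl}ethyl]-2-ethyloxolane | CC(C)[Si](C(C)C)(C(C)C)C#C/C=C/C[C@@H]1O[C@@H]1C[C@H](Br)[C@H]1C[C@H](Br)[C@@H](CC)O1
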